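The chain C1–C6 (C1 the carbinol on oxazole C4, C6 the methyl, oxygens on C3, C4 and C5, CH2 at C2) is a 4-O-myristoyl-2,6-dideoxy-L-lyxo-hexose, so the plan rests on building this hexose de novo as a dihydropyranone. A single catalytic asymmetric hetero-Diels–Alder cyclocondensation of acetaldehyde with a 1-methoxy-3-silyloxy-4-myristoyloxybutadiene forms C4–C5 and O5–C1, closes the pyran ring and sets C4 and C5 cis, with the fatty ester already on O4. Its precursor is the (1Z,3E) silyl dienol ether of (E)-4-methoxy-2-oxobut-3-enyl tetradecanoate. Luche reduction, hydration and oxidation give the δ-lactone, which a 4-magnesiated bis-oxazole attacks at C1; ketone reduction and desilylation finish.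

Key step: step 4

Remark: the chain numbering C1–C6 above is used in the Why lines; the hemiketal of step 13 is taken as an anomeric mixture in equilibrium with its open-chain ketone; a serine-derived oxazole-4-carboxylate has one carbon more at C4 than the target, so that carbon is excised as CO2 (step 12) before the ring is metalated; the (1R,2S) series of the chromium catalyst is assigned by analogy with other aliphatic aldehydes and its sense must be confirmed by correlation.

Step 1
Reactants: 1 trans-1-methoxy-3-(trimethylsilyloxy)buta-1,3-diene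
Product: 2 (E)-1-bromo-4-methoxybut-3-en-2-one
Conditions: NBS, THF, −78 → 0 °C; aq. NaHCO3
Reagents that add atoms: N-bromosuccinimide, O=C1CCC(=O)N1Br
Why: Electrophilic α-bromination of a silyl enol ether: the terminal CH2 of the silyl dienol ether is its nucleophilic carbon, so bromine is delivered there and loss of the silyl group returns the vinylogous ester as the α'-bromo ketone.

Step 2
Reactants: 2 (E)-1-bromo-4-methoxybut-3-en-2-one; 3 myristic acid
Product: 4 (E)-4-methoxy-2-oxobut-3-en-1-yl tetradecanoate
Conditions: K2CO3, DMF, 0 °C → rt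
Reagents that add atoms: none
Why: SN2 displacement of a primary α-bromo ketone by a carboxylate, which is fast at room temperature and leaves the β-methoxy enone untouched because the carboxylate is weakly basic and a poor conjugate donor.

Step 3
Reactants: 4 (E)-4-methoxy-2-oxobut-3-en-1-yl tetradecanoate
Product: 5 (1Z,3E)-2-[(tert-butyldimethylsilyl)oxy]-4-methoxybuta-1,3-dien-1-yl tetradecanoate
Conditions: TBSOTf, Et3N, Et2O, −10 → 0 °C
Reagents that add atoms: tert-butyldimethylsilyl trifluoromethanesulfonate, CC(C)(C)[Si](C)(C)OS(=O)(=O)C(F)(F)F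
Why: Soft enolisation (silyl triflate and tertiary amine) removes a proton from the CH2 flanked by ketone and acyloxy group and gives the Z silyl enol ether (O–Si and O–acyl cis) because that geometry avoids allylic strain with the vinyl ether arm; the tert-butyldimethylsilyl group is chosen so that the waxy, non-distillable diene survives filtration and storage.

Step 4
Reactants: 5 (1Z,3E)-2-[(tert-butyldimethylsilyl)oxy]-4-methoxybuta-1,3-dien-1-yl tetradecanoate; 6 acetaldehyde
Product: 8 (2S,3R)-2-methyl-4-oxo-3,4-dihydro-2H-pyran-3-yl tetradecanoate, via cycloadduct 7 (not isolated)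
Conditions: 6 (3 equiv), CrCl(C27H29NO2) (5 mol%; chloride complex of trivalent chromium with the dianion of (1R,2S)-1-{[3-(1-adamantyl)-2-hydroxy-5-methylbenzylidene]amino}indan-2-ol), 4 Å MS, t-BuOMe, −20 → 0 °C; then CF3CO2H, CH2Cl2, 0 °C
Reagents that add atoms: none
Why: The chromium Lewis acid binds acetaldehyde anti to its methyl group and diene 5 adds through a concerted but asynchronous endo [4+2] transition state, its acyloxy-bearing terminus bonding to the aldehyde carbon (C4–C5) and its methoxy-bearing terminus to the aldehyde oxygen (O5–C1), to give cycloadduct 7, from which trifluoroacetic acid cleaves the silyl enol ether and expels methanol to leave enone 8. The closest known reaction type is the hetero-Diels–Alder reaction of aliphatic aldehydes with substituted 1-methoxy-3-silyloxybutadienes under Schiff-base complexes of trivalent chromium, together with the cis-selective Lewis acid cyclocondensation of 4-acyloxy dienes of this kind in the racemic series. The pyran ring is closed by the intermolecular [4+2] cycloaddition itself (if the reaction went stepwise, by Mukaiyama aldol addition and 6-endo-trig oxa-Michael closure). C5 (ring C2, S) is set by the catalyst, which is expected to leave the Re face of the bound aldehyde open, and C4 (ring C3, R) is set relative to C5 by the endo transition state, since the myristoyloxy group sits on the outside (Z) position of the diene terminus and so ends up cis to the endo methyl group. The step needs Re over Si and endo over exo selectivity and one regiochemistry: the first rests on the ligand, the second on the Z enol ether geometry fixed in step 3, and the third on the polarisation of the diene by its 1-methoxy and 3-silyloxy groups.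

Step 5
Reactants: 8 (2S,3R)-2-methyl-4-oxo-3,4-dihydro-2H-pyran-3-yl tetradecanoate
Product: 9 (2S,3S,4S)-4-hydroxy-2-methyl-3,4-dihydro-2H-pyran-3-yl tetradecanoate (4-O-myristoyl-L-fucal)
Conditions: NaBH4, CeCl3·7H2O, MeOH/CH2Cl2, −78 °C; AcOH quench
Reagents that add atoms: none
Why: Luche 1,2-reduction: in the half-chair of 8 the 2-methyl group is pseudoequatorial and the 3-acyloxy group pseudoaxial, so hydride adds to the ketone anti to the ester and the new carbinol (chain C3, S) is cis to both neighbours, while low temperature and the acidic quench keep the ester from migrating.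

Step 6
Reactants: 9 (2S,3S,4S)-4-hydroxy-2-methyl-3,4-dihydro-2H-pyran-3-yl tetradecanoate
Product: 10 (2S,3R,4S)-4-[(tert-butyldimethylsilyl)oxy]-2-methyl-3,4-dihydro-2H-pyran-3-yl tetradecanoate
Conditions: TBSOTf, 2,6-lutidine, CH2Cl2, −78 °C
Reagents that add atoms: tert-butyldimethylsilyl trifluoromethanesulfonate, CC(C)(C)[Si](C)(C)OS(=O)(=O)C(F)(F)F
Why: Silylation of a hindered secondary alcohol with a silyl triflate and 2,6-lutidine is fast at −78 °C and neither basic nor nucleophilic enough to move the neighbouring cis ester or to open the enol ether.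

Step 7
Reactants: 10 (2S,3R,4S)-4-[(tert-butyldimethylsilyl)oxy]-2-methyl-3,4-dihydro-2H-pyran-3-yl tetradecanoate
Product: 11 (2S,3R,4S)-4-[(tert-butyldimethylsilyl)oxy]-6-hydroxy-2-methyloxan-3-yl tetradecanoate (anomeric mixture)
Conditions: Ph3P·HBr (10 mol%), THF/H2O, rt
Reagents that add atoms: water, O
Why: Acid-catalysed hydration of a glycal: protonation at C2 gives the oxocarbenium ion that water captures at C1 to give the 2-deoxy lactol, and allylic (Ferrier) transposition is not expected because the O3 silyl ether is a poor leaving group.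

Step 8
Reactants: 11 (2S,3R,4S)-4-[(tert-butyldimethylsilyl)oxy]-6-hydroxy-2-methyloxan-3-yl tetradecanoate
Product: 12 (2S,3R,4S)-4-[(tert-butyldimethylsilyl)oxy]-2-methyl-6-oxooxan-3-yl tetradecanoate
Conditions: Dess–Martin periodinane, CH2Cl2, rt
Reagents that add atoms: none
Why: Dess–Martin oxidation of a lactol to the δ-lactone under near-neutral conditions that leave the silyl ether, the ester and the three stereocentres untouched.

Step 9
Reactants: 13 2-(1,3-oxazol-5-yl)acetic acid; 14 L-serine methyl ester hydrochloride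
Product: 16 methyl N-[2-(1,3-oxazol-5-yl)acetyl]-L-serinate, via acyl imidazole 15 (not isolated)
Conditions: CDI, THF, rt; then 14, Et3N, rt
Reagents that add atoms: none
Why: Amide coupling through the acyl imidazole, which acylates the amine of the serine ester much faster than its hydroxyl group; the serine stereocentre is carried only until step 10, where it becomes sp2.

Step 10
Reactants: 16 methyl N-[2-(1,3-oxazol-5-yl)acetyl]-L-serinate
Product: 18 methyl 2-(1,3-oxazol-5-ylmethyl)-1,3-oxazole-4-carboxylate, via oxazoline 17 (not isolated)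
Conditions: Deoxo-Fluor, CH2Cl2, −20 °C; then BrCCl3, DBU, 0 °C → rt
Reagents that add atoms: none
Why: Cyclodehydration of a β-hydroxy amide with an aminosulfur trifluoride gives the oxazoline by displacement of the activated primary hydroxyl by the amide oxygen, and bromination–dehydrobromination of its C4 ester enolate with BrCCl3 and DBU aromatises it to the oxazole in the same flask.

Step 11
Reactants: 18 methyl 2-(1,3-oxazol-5-ylmethyl)-1,3-oxazole-4-carboxylate
Product: 19 2-(1,3-oxazol-5-ylmethyl)-1,3-oxazole-4-carboxylic acid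
Conditions: LiOH, THF/H2O, 0 °C; then 1 M HCl to pH 3
Reagents that add atoms: lithium hydroxide, [Li+].[OH-]
Why: Saponification of a heteroaryl methyl ester with LiOH at 0 °C, followed by acidification to the free acid.

Step 12
Reactants: 19 2-(1,3-oxazol-5-ylmethyl)-1,3-oxazole-4-carboxylic acid
Product: 20 4-iodo-2-(1,3-oxazol-5-ylmethyl)-1,3-oxazole
Conditions: [Cu(MeCN)4]BF4 (20 mol%), NIS, MeCN, 365 nm LED, rt
Reagents that add atoms: N-iodosuccinimide, O=C1CCC(=O)N1I
Why: Copper-catalysed decarboxylative iodination of a heteroaryl carboxylic acid by ligand-to-metal charge transfer: irradiation of the carboxylate of divalent copper gives the aroyloxy radical, which loses CO2, and the oxazol-4-yl radical takes iodine from NIS, so that the carboxyl carbon, which the target does not contain, is replaced by the handle for metalation.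

Step 13
Reactants: 20 4-iodo-2-(1,3-oxazol-5-ylmethyl)-1,3-oxazole; 12 (2S,3R,4S)-4-[(tert-butyldimethylsilyl)oxy]-2-methyl-6-oxooxan-3-yl tetradecanoate
Product: 22 (2S,3R,4S)-4-[(tert-butyldimethylsilyl)oxy]-6-hydroxy-2-methyl-6-[2-(1,3-oxazol-5-ylmethyl)-1,3-oxazol-4-yl]oxan-3-yl tetradecanoate (anomeric mixture), via oxazolyl Grignard reagent 21 (not isolated)
Conditions: 20, iPrMgCl·LiCl, THF, −78 °C; then 12, −78 → −40 °C; AcOH, then aq. NH4Cl
Reagents that add atoms: none
Why: Iodine–magnesium exchange of a heteroaryl iodide at −78 °C should outrun deprotonation of the other oxazole at C2 or of the CH2 between the rings, and the 4-oxazolyl Grignard reagent then adds once to the δ-lactone (addition of an aryl Grignard reagent to a lactone), which is far more electrophilic than the hindered myristate, the magnesium hemiketal alkoxide resisting a second addition until work-up.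

Step 14
Reactants: 22 (2S,3R,4S)-4-[(tert-butyldimethylsilyl)oxy]-6-hydroxy-2-methyl-6-[2-(1,3-oxazol-5-ylmethyl)-1,3-oxazol-4-yl]oxan-3-yl tetradecanoate
Product: 24 (2S,3R,4S,6R)-4-[(tert-butyldimethylsilyl)oxy]-2,6-dihydroxy-6-[2-(1,3-oxazol-5-ylmethyl)-1,3-oxazol-4-yl]hexan-3-yl tetradecanoate, via open-chain hydroxy ketone 23 (not isolated)
Conditions: RuCl[(R,R)-TsDPEN](p-cymene) (5 mol%), HCO2H/Et3N (5:2), CH2Cl2, rt
Reagents that add atoms: none
Why: Noyori asymmetric transfer hydrogenation of a heteroaryl ketone: hemiketal 22 equilibrates with ketone 23 in the formic acid/triethylamine medium and only the ketone is reduced, the (R,R)-TsDPEN ruthenium hydride delivering hydrogen in the sense known for aryl alkyl ketones to give the (R)-carbinol at C1, which is 1,3-syn to O3, under catalyst control.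

Step 15
Reactants: 24 (2S,3R,4S,6R)-4-[(tert-butyldimethylsilyl)oxy]-2,6-dihydroxy-6-[2-(1,3-oxazol-5-ylmethyl)-1,3-oxazol-4-yl]hexan-3-yl tetradecanoate
Product: 25 (2S,3R,4S,6R)-2,4,6-trihydroxy-6-[2-(1,3-oxazol-5-ylmethyl)-1,3-oxazol-4-yl]hexan-3-yl tetradecanoate (CNP0268144.1)
Conditions: HF·pyridine, pyridine, THF, 0 °C → rt; aq. NaHCO3 to pH 7
Reagents that add atoms: none
Why: Fluoride-mediated cleavage of a secondary silyl ether under buffered acidic conditions, chosen over basic fluoride so that the C4 myristate does not migrate to the flanking hydroxyl groups.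

Compound list
1 | trans-1-methoxy-3-(trimethylsilyloxy)buta-1,3-diene | CO/C=C/C(=C)O[Si](C)(C)C | starting material
2 | (E)-1-bromo-4-methoxybut-3-en-2-one | CO/C=C/C(=O)CBr | intermediate
3 | myristic acid (tetradecanoic acid) | CCCCCCCCCCCCCC(=O)O | starting material
4 | (E)-4-methoxy-2-oxobut-3-en-1-yl tetradecanoate | CO/C=C/C(=O)COC(=O)CCCCCCCCCCCCC | intermediate
5 | (1Z,3E)-2-[(tert-butyldimethylsilyl)oxy]-4-methoxybuta-1,3-dien-1-yl tetradecanoate | CO/C=C/C(=C/OC(=O)CCCCCCCCCCCCC)O[Si](C)(C)C(C)(C)C | intermediate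
6 | acetaldehyde | CC=O | starting material
7 | (2S,3R,6S)-4-[(tert-butyldimethylsilyl)oxy]-6-methoxy-2-methyl-3,6-dihydro-2H-pyran-3-yl tetradecanoate (cycloadduct, not isolated) | C[C@H]1[C@@H](OC(=O)CCCCCCCCCCCCC)C(O[Si](C)(C)C(C)(C)C)=C[C@@H](OC)O1 | intermediate
8 | (2S,3R)-2-methyl-4-oxo-3,4-dihydro-2H-pyran-3-yl tetradecanoate | C[C@H]1[C@@H](OC(=O)CCCCCCCCCCCCC)C(=O)C=CO1 | intermediate
9 | (2S,3S,4S)-4-hydroxy-2-methyl-3,4-dihydro-2H-pyran-3-yl tetradecanoate | C[C@H]1[C@@H](OC(=O)CCCCCCCCCCCCC)[C@@H](O)C=CO1 | intermediate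
10 | (2S,3R,4S)-4-[(tert-butyldimethylsilyl)oxy]-2-methyl-3,4-dihydro-2H-pyran-3-yl tetradecanoate | C[C@H]1[C@@H](OC(=O)CCCCCCCCCCCCC)[C@@H](O[Si](C)(C)C(C)(C)C)C=CO1 | intermediate
11 | (2S,3R,4S)-4-[(tert-butyldimethylsilyl)oxy]-6-hydroxy-2-methyloxan-3-yl tetradecanoate (anomeric mixture) | C[C@H]1[C@@H](OC(=O)CCCCCCCCCCCCC)[C@@H](O[Si](C)(C)C(C)(C)C)CC(O)O1 | intermediate
12 | (2S,3R,4S)-4-[(tert-butyldimethylsilyl)oxy]-2-methyl-6-oxooxan-3-yl tetradecanoate | C[C@H]1[C@@H](OC(=O)CCCCCCCCCCCCC)[C@@H](O[Si](C)(C)C(C)(C)C)CC(=O)O1 | intermediate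
13 | 2-(1,3-oxazol-5-yl)acetic acid | OC(=O)Cc1cnco1 | starting material
14 | L-serine methyl ester hydrochloride | Cl.COC(=O)[C@@H](N)CO | starting material
15 | 1-[2-(1,3-oxazol-5-yl)acetyl]-1H-imidazole (not isolated) | O=C(Cc1cnco1)n1ccnc1 | intermediate
16 | methyl N-[2-(1,3-oxazol-5-yl)acetyl]-L-serinate | COC(=O)[C@@H](NC(=O)Cc1cnco1)CO | intermediate
17 | methyl (4S)-2-(1,3-oxazol-5-ylmethyl)-4,5-dihydro-1,3-oxazole-4-carboxylate (not isolated) | COC(=O)[C@@H]1COC(Cc2cnco2)=N1 | intermediate
18 | methyl 2-(1,3-oxazol-5-ylmethyl)-1,3-oxazole-4-carboxylate | COC(=O)c1coc(Cc2cnco2)n1 | intermediate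
19 | 2-(1,3-oxazol-5-ylmethyl)-1,3-oxazole-4-carboxylic acid | OC(=O)c1coc(Cc2cnco2)n1 | intermediate
20 | 4-iodo-2-(1,3-oxazol-5-ylmethyl)-1,3-oxazole | Ic1coc(Cc2cnco2)n1 | intermediate
21 | chloro[2-(1,3-oxazol-5-ylmethyl)-1,3-oxazol-4-yl]magnesium (not isolated) | Cl[Mg]c1coc(Cc2cnco2)n1 | intermediate
22 | (2S,3R,4S)-4-[(tert-butyldimethylsilyl)oxy]-6-hydroxy-2-methyl-6-[2-(1,3-oxazol-5-ylmethyl)-1,3-oxazol-4-yl]oxan-3-yl tetradecanoate (anomeric mixture) | C[C@H]1[C@@H](OC(=O)CCCCCCCCCCCCC)[C@@H](O[Si](C)(C)C(C)(C)C)CC(O)(c2coc(Cc3cnco3)n2)O1 | intermediate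
23 | (2S,3R,4S)-4-[(tert-butyldimethylsilyl)oxy]-2-hydroxy-6-oxo-6-[2-(1,3-oxazol-5-ylmethyl)-1,3-oxazol-4-yl]hexan-3-yl tetradecanoate (not isolated) | C[C@H](O)[C@@H](OC(=O)CCCCCCCCCCCCC)[C@@H](O[Si](C)(C)C(C)(C)C)CC(=O)c1coc(Cc2cnco2)n1 | intermediate
24 | (2S,3R,4S,6R)-4-[(tert-butyldimethylsilyl)oxy]-2,6-dihydroxy-6-[2-(1,3-oxazol-5-ylmethyl)-1,3-oxazol-4-yl]hexan-3-yl tetradecanoate | C[C@H](O)[C@@H](OC(=O)CCCCCCCCCCCCC)[C@@H](O[Si](C)(C)C(C)(C)C)C[C@@H](O)c1coc(Cc2cnco2)n1 | intermediate
25 | (2S,3R,4S,6R)-2,4,6-trihydroxy-6-[2-(1,3-oxazol-5-ylmethyl)-1,3-oxazol-4-yl]hexan-3-yl tetradecanoate | CCCCCCCCCCCCCC(=O)O[C@H]([C@H](C)O)[C@@H](O)C[C@@H](O)c1coc(Cc2cnco2)n1 | target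

Total step count: 15. Longest linear sequence: 11 steps (steps 1–8, then 13–15); the bis-oxazole branch is steps 9–12.

Steps most likely to fail

1. Step 4. The acyloxy group makes the diene less nucleophilic, so the mild chiral Lewis acid may turn over slowly while acetaldehyde oligomerises. A stepwise aldol pathway or an exo approach would also erode the cis relationship and the enantioselectivity. Fallback: setting out from 5 and 6, the cyclocondensation is run with the achiral Lewis acid Eu(fod)3 in CH2Cl2, the cis-selective racemic version. This gives the cycloadduct as a racemate, that is 7 together with its enantiomer (2R,3S,6R)-4-[(tert-butyldimethylsilyl)oxy]-6-methoxy-2-methyl-3,6-dihydro-2H-pyran-3-yl tetradecanoate F1. Trifluoroacetic acid converts it into the racemic cis-pyranone, 8 together with (2R,3S)-2-methyl-4-oxo-3,4-dihydro-2H-pyran-3-yl tetradecanoate F2. Preparative chromatography on a chiral stationary phase separates the two, and the route is rejoined at 8.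

2. Step 13. Proton transfer from the C2–H of the terminal oxazole or from the CH2 between the rings to iPrMgCl or to the aryl Grignard reagent would metalate the wrong position and return reduced bis-oxazole. Attack on the myristate is a second possible leak. Fallback: setting out from lactol 11 (step 8 is left out) and iodide 20, a Nozaki–Hiyama–Kishi coupling (CrCl2, NiCl2 cat., DMF, rt) replaces the Grignard reagent by a non-basic arylchromium species. This adds to the open-chain aldehyde tautomer of 11, (2S,3R,4S)-4-[(tert-butyldimethylsilyl)oxy]-2-hydroxy-6-oxohexan-3-yl tetradecanoate F3. The C1 carbinol should form as 24 together with its C1 epimer (2S,3R,4S,6S)-4-[(tert-butyldimethylsilyl)oxy]-2,6-dihydroxy-6-[2-(1,3-oxazol-5-ylmethyl)-1,3-oxazol-4-yl]hexan-3-yl tetradecanoate F4. MnO2 in CH2Cl2 then oxidises only the oxazolyl carbinol of both epimers to ketone 23, which closes to hemiketal 22, where the route is rejoined.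

3. Step 14. The reduction may be throttled if the ring–chain equilibrium lies far on the hemiketal side, and catalyst control may be eroded by the existing stereocentres or by chelation of ruthenium between the oxazole nitrogen and the ketone. Either would give slow conversion or a mixture at C1. Fallback: setting out from 22, the O3 silyl group is removed first (HF·pyridine, THF) to give (2S,3S,4S)-4,6-dihydroxy-2-methyl-6-[2-(1,3-oxazol-5-ylmethyl)-1,3-oxazol-4-yl]oxan-3-yl tetradecanoate F5. This is in equilibrium with the β-hydroxy ketone (2S,3R,4S)-2,4-dihydroxy-6-oxo-6-[2-(1,3-oxazol-5-ylmethyl)-1,3-oxazol-4-yl]hexan-3-yl tetradecanoate F6. Narasaka–Prasad reduction (Et2BOMe, NaBH4, THF/MeOH, −78 °C) of the boron chelate between the C3 hydroxyl and the ketone sets the C1 hydroxyl syn to O3 under substrate control and leads directly to target 25.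

Further compounds
F1 | step 4 | (2R,3S,6R)-4-[(tert-butyldimethylsilyl)oxy]-6-methoxy-2-methyl-3,6-dihydro-2H-pyran-3-yl tetradecanoate | C[C@@H]1[C@H](OC(=O)CCCCCCCCCCCCC)C(O[Si](C)(C)C(C)(C)C)=C[C@H](OC)O1
F2 | step 4 | (2R,3S)-2-methyl-4-oxo-3,4-dihydro-2H-pyran-3-yl tetradecanoate | C[C@@H]1[C@H](OC(=O)CCCCCCCCCCCCC)C(=O)C=CO1
F3 | step 13 | (2S,3R,4S)-4-[(tert-butyldimethylsilyl)oxy]-2-hydroxy-6-oxohexan-3-yl tetradecanoate | C[C@H](O)[C@@H](OC(=O)CCCCCCCCCCCCC)[C@@H](O[Si](C)(C)C(C)(C)C)CC=O
F4 | step 13 | (2S,3R,4S,6S)-4-[(tert-butyldimethylsilyl)oxy]-2,6-dihydroxy-6-[2-(1,3-oxazol-5-ylmethyl)-1,3-oxazol-4-yl]hexan-3-yl tetradecanoate | C[C@H](O)[C@@H](OC(=O)CCCCCCCCCCCCC)[C@@H](O[Si](C)(C)C(C)(C)C)C[C@H](O)c1coc(Cc2cnco2)n1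
F5 | step 14 | (2S,3S,4S)-4,6-dihydroxy-2-methyl-6-[2-(1,3-oxazol-5-ylmethyl)-1,3-oxazol-4-yl]oxan-3-yl tetradecanoate | C[C@H]1[C@@H](OC(=O)CCCCCCCCCCCCC)[C@@H](O)CC(O)(c2coc(Cc3cnco3)n2)O1
F6 | step 14 | (2S,3R,4S)-2,4-dihydroxy-6-oxo-6-[2-(1,3-oxazol-5-ylmethyl)-1,3-oxazol-4-yl]hexan-3-yl tetradecanoate | C[C@H](O)[C@@H](OC(=O)CCCCCCCCCCCCC)[C@@H](O)CC(=O)c1coc(Cc2cnco2)n1
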